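A direct plan would close ring C in one pot from the 2-arylacrylic acid A1 and the aryne released from the silyl triflate A2 (insertion into the acyl C–O bond, then oxa-Michael closure), which would give the MOM-protected isoflavanone A3 as a racemate.
C3 would then be repaired: transfer hydrogenation under dynamic kinetic resolution to the cis-chromanol A4, reoxidation to the ketone, and removal of three MOM ethers with HCl in methanol.
Weak point 1, the ring closure that creates C3: the centre would arise by unselective protonation of an enolate, so the only stereocentre would be set racemic and corrected by a reduction/oxidation pair that builds nothing and makes a C4 centre only to erase it.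
Weak point 2, the run-up to the two partners: ring B would need its OMe and OH exchanged (demethylation to catechol A5, then a remethylation whose site selectivity rests on a small acidity difference), and A2 would cost four steps of carbamate, silyl and triflate handling for a fragment that brings only ring A.
Weak point 3, the last step: acid would meet the epimerisable C3–H and the acid-sensitive prenyl alkene at a stage where nothing can be repaired.

**Retrosynthetic overview**
Feature used: C2 of ring C is a CH2 bound only to O1 and to the stereocentre C3, so it can be the methyl carbon of an aryl methyl ether; C3 is the α-carbon of the C4 ketone and carries ring B.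
Key disconnection C2–C3: target ⇐ silyl ether 12 ⇐ α-aryl-α-diazoketone 11, whose C3 carbene would insert into a C–H bond of the ortho OMe group of ring A, closing ring C and setting C3 in one event.
11 ⇐ deoxybenzoin 10 (diazo transfer) ⇐ acetophenone 2 + bromide 9 (Pd α-arylation forms C3–C1′); 9 ⇐ 2,4,6-tribromoanisole by two ortho-selective Br/Li exchanges.
Rings A and B are bought; ring C closes last, at C2–C3, after C4–C4a (bought), O1–C2 (bought as OMe) and C3–C1′ are in place.
C3 is created once, at the ketone oxidation level and without base, so no redox repair is needed; the anisole already has OMe between the two sites to be functionalised, so no OMe/OH exchange; the end game uses buffered fluoride, not acid.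

Key step: step 7

Assumption: 1-(2,4-dihydroxy-6-methoxyphenyl)ethanone is taken as a catalogue compound.
Assumption: whichever catalyst enantiomer delivers 3S in the new insertion is used; the first run would show which one that is.

Step 1
Reactants: 1 1-(2,4-dihydroxy-6-methoxyphenyl)ethanone
Product: 2 1-[2-methoxy-4,6-bis(triisopropylsilyloxy)phenyl]ethanone
Conditions: TIPSCl (2.5 equiv), imidazole, DMAP (cat.), DMF, 50 °C
Reagents that add atoms: chlorotri(propan-2-yl)silane CC(C)[Si](Cl)(C(C)C)C(C)C
Why: O-silylation of both phenols (substitution at silicon, warming for the hydroxyl that is hydrogen-bonded to the acetyl group); the triisopropylsilyl ether is chosen because it has no C–H bond on a carbon next to oxygen, its oxygen is hindered, and it withstands phosphate and amidine bases.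

Step 2
Reactants: 3 1,3,5-tribromo-2-methoxybenzene (2,4,6-tribromoanisole)
Product: 5 1,5-dibromo-2-methoxy-3-(3-methylbut-2-enyl)benzene, via aryllithium 4 (not isolated)
Conditions: n-BuLi (1.0 equiv), Et2O, −78 °C; CuBr·SMe2 (10 mol%), prenyl bromide, −78 to 0 °C
Reagents that add atoms: 1-bromo-3-methylbut-2-ene CC(C)=CCBr
Why: Bromine–lithium exchange takes place at a bromine ortho to the methoxy group, where the aryllithium is stabilised by coordination and induction (the two ortho sites are equivalent), and copper-catalysed allylic substitution at the primary carbon of prenyl bromide gives the linear prenyl arene.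

Step 3
Reactants: 5 1,5-dibromo-2-methoxy-3-(3-methylbut-2-enyl)benzene
Product: 8 5-bromo-2-methoxy-3-(3-methylbut-2-enyl)phenol, via aryllithium 6 (not isolated), via dimethyl arylboronate 7 (not isolated)
Conditions: n-BuLi (1.05 equiv), Et2O, −78 °C; B(OMe)3, −78 °C to rt; H2O2 (30% aq.), NaOH (aq.), 0 °C
Reagents that add atoms: hydrogen peroxide OO; trimethyl borate COB(OC)OC (its atoms stay only in 7)
Why: A second ortho-selective bromine–lithium exchange (the para bromine has no neighbouring oxygen), borylation, and oxidative 1,2-shift of the aryl group from boron to oxygen with alkaline hydrogen peroxide give the phenol; alkaline peroxide does not epoxidise the isolated alkene.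

Step 4
Reactants: 8 5-bromo-2-methoxy-3-(3-methylbut-2-enyl)phenol
Product: 9 [5-bromo-2-methoxy-3-(3-methylbut-2-enyl)phenoxy]triisopropylsilane
Conditions: TIPSCl, imidazole, DMF, rt
Reagents that add atoms: chlorotri(propan-2-yl)silane CC(C)[Si](Cl)(C(C)C)C(C)C
Why: Standard silylation of an unhindered phenol gives the same protecting group as on ring A, so that one fluoride step unmasks all three phenols at the end.

Step 5
Reactants: 2 1-[2-methoxy-4,6-bis(triisopropylsilyloxy)phenyl]ethanone (1.2 equiv); 9 [5-bromo-2-methoxy-3-(3-methylbut-2-enyl)phenoxy]triisopropylsilane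
Product: 10 1-[2-methoxy-4,6-bis(triisopropylsilyloxy)phenyl]-2-[4-methoxy-3-(3-methylbut-2-enyl)-5-(triisopropylsilyloxy)phenyl]ethanone
Conditions: Pd(OAc)2 (3 mol%), XPhos (6 mol%), K3PO4, toluene, 90 °C
Reagents that add atoms: none
Why: Palladium-catalysed α-arylation of a methyl ketone (Buchwald–Hartwig type): zerovalent palladium formed in the flask adds to the only C–Br bond of 9, the potassium enolate of 2 binds and reductive elimination forms C3–C1′; the bulky ligand and the more acidic, more hindered product stop a second arylation, and anhydrous phosphate spares the aryl silyl ethers.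

Step 6
Reactants: 10 1-[2-methoxy-4,6-bis(triisopropylsilyloxy)phenyl]-2-[4-methoxy-3-(3-methylbut-2-enyl)-5-(triisopropylsilyloxy)phenyl]ethanone
Product: 11 2-diazo-1-[2-methoxy-4,6-bis(triisopropylsilyloxy)phenyl]-2-[4-methoxy-3-(3-methylbut-2-enyl)-5-(triisopropylsilyloxy)phenyl]ethanone
Conditions: p-ABSA (1.5 equiv), DBU (1.5 equiv), MeCN, 0 °C to rt
Reagents that add atoms: 4-acetamidobenzenesulfonyl azide CC(=O)Nc1ccc(cc1)S(=O)(=O)N=[N+]=[N-]
Why: Regitz diazo transfer: the CH2 of the deoxybenzoin is benzylic and α to the ketone, so DBU forms the enolate and it takes N2 from the sulfonyl azide without prior activation; dry amidine base leaves the silyl ethers and the alkene alone.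

Step 7
Reactants: 11 2-diazo-1-[2-methoxy-4,6-bis(triisopropylsilyloxy)phenyl]-2-[4-methoxy-3-(3-methylbut-2-enyl)-5-(triisopropylsilyloxy)phenyl]ethanone
Product: 12 (3S)-3-[4-methoxy-3-(3-methylbut-2-enyl)-5-(triisopropylsilyloxy)phenyl]-5,7-bis(triisopropylsilyloxy)chroman-4-one
Conditions: Rh2(PTAD)4 (dirhodium tetrakis[(1-adamantyl)(phthalimido)acetate], 1 mol%; the enantiomer that gives the 3S product), 4 Å MS, CH2Cl2, slow addition of 11 (final 0.01 M), 0 °C to rt
Reagents that add atoms: none
Why: Proposed new method: the dirhodium catalyst expels N2 from 11 and gives an electrophilic aryl(acyl)carbene at C3; because both positions ortho to the carbonyl on ring A are substituted, the aroyl group is twisted and the only C–H bonds within reach of a five- or six-membered transition state are those of the ortho methoxy group, made hydridic by the oxygen lone pair, so a concerted, asynchronous insertion (hydride shift to C3 while C2–C3 forms) should give 12 and release the catalyst. The closest known reaction types are the intramolecular C–H insertion of 2-alkoxyphenyl α-diazoketones next to the ether oxygen, which gives chroman-4-ones under divalent rhodium carboxylate catalysis, and the cyclisation of α-aryl-α-diazoketones to α-aryl cycloalkanones; new is their combination, an aryl ketone carbene inserting into a primary O–CH3 bond. Ring C closes by 1,6-insertion through a six-membered transition state that contains O1 (a 1,5-insertion is impossible, since that position is the oxygen itself). C3 is the only new stereocentre and is formed at the carbene carbon; its configuration is set by the catalyst, whose four chiral phthalimido-carboxylate ligands leave one face of the carbene open to the C–H bond, and since no base is present the α-aryl ketone should not epimerise afterwards. The step needs chemoselectivity for insertion over oxonium ylide formation and over bimolecular reactions: an ylide at the methoxy oxygen has no low-energy 1,2-shift for a methyl group and should revert, the silyloxy oxygen is hindered and weakly basic, the trisubstituted prenyl alkene is a poor partner for a donor/acceptor carbene, and slow addition at high dilution suppresses dimerisation.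

Step 8
Reactants: 12 (3S)-3-[4-methoxy-3-(3-methylbut-2-enyl)-5-(triisopropylsilyloxy)phenyl]-5,7-bis(triisopropylsilyloxy)chroman-4-one
Product: 13 (3S)-5,7-dihydroxy-3-[3-hydroxy-4-methoxy-5-(3-methylbut-2-enyl)phenyl]chroman-4-one (target)
Conditions: Bu4NF (3.6 equiv), AcOH (4 equiv), THF, 0 °C
Reagents that add atoms: none
Why: Fluoride-induced cleavage of the three aryl silyl ethers (attack at silicon, phenoxide as leaving group); acetic acid protonates each phenoxide as it forms, so no base strong enough to enolise C3 should persist, and neither fluoride nor acetic acid touches the prenyl alkene.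

**Compound list**

1 | 1-(2,4-dihydroxy-6-methoxyphenyl)ethanone | CC(=O)c1c(O)cc(O)cc1OC | starting material
2 | 1-[2-methoxy-4,6-bis(triisopropylsilyloxy)phenyl]ethanone | CC(=O)c1c(O[Si](C(C)C)(C(C)C)C(C)C)cc(O[Si](C(C)C)(C(C)C)C(C)C)cc1OC | intermediate
3 | 1,3,5-tribromo-2-methoxybenzene (2,4,6-tribromoanisole) | COc1c(Br)cc(Br)cc1Br | starting material
4 | (3,5-dibromo-2-methoxyphenyl)lithium | [Li]c1cc(Br)cc(Br)c1OC | intermediate
5 | 1,5-dibromo-2-methoxy-3-(3-methylbut-2-enyl)benzene | COc1c(Br)cc(Br)cc1CC=C(C)C | intermediate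
6 | [5-bromo-2-methoxy-3-(3-methylbut-2-enyl)phenyl]lithium | [Li]c1cc(Br)cc(CC=C(C)C)c1OC | intermediate
7 | dimethyl [5-bromo-2-methoxy-3-(3-methylbut-2-enyl)phenyl]boronate | COB(OC)c1cc(Br)cc(CC=C(C)C)c1OC | intermediate
8 | 5-bromo-2-methoxy-3-(3-methylbut-2-enyl)phenol | COc1c(O)cc(Br)cc1CC=C(C)C | intermediate
9 | [5-bromo-2-methoxy-3-(3-methylbut-2-enyl)phenoxy]triisopropylsilane | COc1c(O[Si](C(C)C)(C(C)C)C(C)C)cc(Br)cc1CC=C(C)C | intermediate
10 | 1-[2-methoxy-4,6-bis(triisopropylsilyloxy)phenyl]-2-[4-methoxy-3-(3-methylbut-2-enyl)-5-(triisopropylsilyloxy)phenyl]ethanone | COc1cc(O[Si](C(C)C)(C(C)C)C(C)C)cc(O[Si](C(C)C)(C(C)C)C(C)C)c1C(=O)Cc1cc(CC=C(C)C)c(OC)c(O[Si](C(C)C)(C(C)C)C(C)C)c1 | intermediate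
11 | 2-diazo-1-[2-methoxy-4,6-bis(triisopropylsilyloxy)phenyl]-2-[4-methoxy-3-(3-methylbut-2-enyl)-5-(triisopropylsilyloxy)phenyl]ethanone | COc1cc(O[Si](C(C)C)(C(C)C)C(C)C)cc(O[Si](C(C)C)(C(C)C)C(C)C)c1C(=O)C(=[N+]=[N-])c1cc(CC=C(C)C)c(OC)c(O[Si](C(C)C)(C(C)C)C(C)C)c1 | intermediate
12 | (3S)-3-[4-methoxy-3-(3-methylbut-2-enyl)-5-(triisopropylsilyloxy)phenyl]-5,7-bis(triisopropylsilyloxy)chroman-4-one | CC(C)=CCc1cc([C@H]2COc3cc(O[Si](C(C)C)(C(C)C)C(C)C)cc(O[Si](C(C)C)(C(C)C)C(C)C)c3C2=O)cc(O[Si](C(C)C)(C(C)C)C(C)C)c1OC | intermediate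
13 | (3S)-5,7-dihydroxy-3-[3-hydroxy-4-methoxy-5-(3-methylbut-2-enyl)phenyl]chroman-4-one | COc1c(O)cc([C@H]2COc3cc(O)cc(O)c3C2=O)cc1CC=C(C)C | target

**Step count and risks**

Total step count: 8. Longest linear sequence: 7 steps (steps 2 to 8, from 3 to 13).

Steps most likely to fail:

1. Step 7 (the proposed new method). The carbene could be diverted before it reaches the methoxy C–H bond (ylide chemistry at an ether oxygen, dimerisation, reaction with the alkene of a second molecule), or the insertion could proceed with poor facial selectivity. The fallback uses known chemistry, sets out from bromide 9 and comes back at 12. Commercial 5,7-dihydroxychroman-4-one F1 would be silylated (TIPSCl, imidazole, DMF) to 5,7-bis(triisopropylsilyloxy)chroman-4-one F2. Palladium-catalysed α-arylation of F2 with 9 (Pd2(dba)3, XPhos, K3PO4, toluene, 90 °C) would give the racemic isoflavanone F3. Transfer hydrogenation under dynamic kinetic resolution (RuCl[(S,S)-TsDPEN](p-cymene), HCO2H/Et3N, EtOAc, 40 °C) would give the cis-(3S,4S)-chromanol F4, and Dess–Martin oxidation under bicarbonate buffer would return the ketone 12.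

2. Step 5. The enolate of the doubly ortho-substituted ketone may couple slowly, and long heating with base may cause silyl migration or loss. The fallback sets out from 2 and 9 and comes back at 11, forming the C3–C1′ bond at the diazo stage at room temperature. Ketone 2 would be trifluoroacetylated (LiN(SiMe3)2, CF3CO2CH2CF3, THF, −78 °C) to the 1,3-diketone F5, and detrifluoroacetylative diazo transfer (MsN3, Et3N, H2O, MeCN) would give the acyldiazomethane F6. Bromide 9 would be converted into the aryl iodide F7 (t-BuLi, Et2O, −78 °C; ICH2CH2I). Palladium-catalysed C–H arylation of F6 with F7 (Pd(PPh3)4, Ag2CO3, Et3N, toluene, rt) would give 11 directly.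

3. Step 8. Cleavage of the hindered silyl ether at O5 may lag, and longer exposure to fluoride could allow epimerisation at C3 through the enol. The fallback sets out from 11 and comes back at 13; it moves the fluoride step in front of the creation of the stereocentre. Diazoketone 11 would be desilylated (Bu4NF, THF, 0 °C) to the triphenol F8 and re-protected (Et3SiCl, imidazole, CH2Cl2) as the tris(triethylsilyl) ether F9. The insertion of step 7 would then give the tris(triethylsilyl) isoflavanone F10, whose labile aryl silyl ethers would be solvolysed with AcOH/THF/H2O at rt to 13 without fluoride or base.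

**Further compounds**

F1 | step 7 | 5,7-dihydroxychroman-4-one | O=C1CCOc2cc(O)cc(O)c12
F2 | step 7 | 5,7-bis(triisopropylsilyloxy)chroman-4-one | O=C1CCOc2cc(O[Si](C(C)C)(C(C)C)C(C)C)cc(O[Si](C(C)C)(C(C)C)C(C)C)c12
F3 | step 7 | (±)-3-[4-methoxy-3-(3-methylbut-2-enyl)-5-(triisopropylsilyloxy)phenyl]-5,7-bis(triisopropylsilyloxy)chroman-4-one | CC(C)=CCc1cc(C2COc3cc(O[Si](C(C)C)(C(C)C)C(C)C)cc(O[Si](C(C)C)(C(C)C)C(C)C)c3C2=O)cc(O[Si](C(C)C)(C(C)C)C(C)C)c1OC
F4 | step 7 | (3S,4S)-3-[4-methoxy-3-(3-methylbut-2-enyl)-5-(triisopropylsilyloxy)phenyl]-5,7-bis(triisopropylsilyloxy)chroman-4-ol (cis) | CC(C)=CCc1cc([C@H]2COc3cc(O[Si](C(C)C)(C(C)C)C(C)C)cc(O[Si](C(C)C)(C(C)C)C(C)C)c3[C@H]2O)cc(O[Si](C(C)C)(C(C)C)C(C)C)c1OC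
F5 | step 5 | 4,4,4-trifluoro-1-[2-methoxy-4,6-bis(triisopropylsilyloxy)phenyl]butane-1,3-dione | COc1cc(O[Si](C(C)C)(C(C)C)C(C)C)cc(O[Si](C(C)C)(C(C)C)C(C)C)c1C(=O)CC(=O)C(F)(F)F
F6 | step 5 | 2-diazo-1-[2-methoxy-4,6-bis(triisopropylsilyloxy)phenyl]ethanone | COc1cc(O[Si](C(C)C)(C(C)C)C(C)C)cc(O[Si](C(C)C)(C(C)C)C(C)C)c1C(=O)C=[N+]=[N-]
F7 | step 5 | [5-iodo-2-methoxy-3-(3-methylbut-2-enyl)phenoxy]triisopropylsilane | COc1c(O[Si](C(C)C)(C(C)C)C(C)C)cc(I)cc1CC=C(C)C
F8 | step 8 | 2-diazo-1-(2,4-dihydroxy-6-methoxyphenyl)-2-[3-hydroxy-4-methoxy-5-(3-methylbut-2-enyl)phenyl]ethanone | COc1cc(O)cc(O)c1C(=O)C(=[N+]=[N-])c1cc(CC=C(C)C)c(OC)c(O)c1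
F9 | step 8 | 2-diazo-1-[2-methoxy-4,6-bis(triethylsilyloxy)phenyl]-2-[4-methoxy-3-(3-methylbut-2-enyl)-5-(triethylsilyloxy)phenyl]ethanone | COc1cc(O[Si](CC)(CC)CC)cc(O[Si](CC)(CC)CC)c1C(=O)C(=[N+]=[N-])c1cc(CC=C(C)C)c(OC)c(O[Si](CC)(CC)CC)c1
F10 | step 8 | (3S)-3-[4-methoxy-3-(3-methylbut-2-enyl)-5-(triethylsilyloxy)phenyl]-5,7-bis(triethylsilyloxy)chroman-4-one | CC(C)=CCc1cc([C@H]2COc3cc(O[Si](CC)(CC)CC)cc(O[Si](CC)(CC)CC)c3C2=O)cc(O[Si](CC)(CC)CC)c1OC
A1 | direct plan | 2-[4-methoxy-3-(methoxymethoxy)-5-(3-methylbut-2-enyl)phenyl]prop-2-enoic acid | C=C(C(=O)O)c1cc(CC=C(C)C)c(OC)c(OCOC)c1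
A2 | direct plan | 3,5-bis(methoxymethoxy)-2-(trimethylsilyl)phenyl trifluoromethanesulfonate | COCOc1cc(OCOC)c([Si](C)(C)C)c(OS(=O)(=O)C(F)(F)F)c1
A3 | direct plan | (±)-5,7-bis(methoxymethoxy)-3-[4-methoxy-3-(methoxymethoxy)-5-(3-methylbut-2-enyl)phenyl]chroman-4-one | CC(C)=CCc1cc(C2COc3cc(OCOC)cc(OCOC)c3C2=O)cc(OCOC)c1OC
A4 | direct plan | (3S,4S)-5,7-bis(methoxymethoxy)-3-[4-methoxy-3-(methoxymethoxy)-5-(3-methylbut-2-enyl)phenyl]chroman-4-ol (cis) | CC(C)=CCc1cc([C@H]2COc3cc(OCOC)cc(OCOC)c3[C@H]2O)cc(OCOC)c1OC
A5 | direct plan | 1-(3-bromo-4,5-dihydroxyphenyl)ethanone | CC(=O)c1cc(O)c(O)c(Br)c1
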